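**Retrosynthetic overview**
- The target comes from global desilylation of a tris-silyl ether, after a substrate-controlled 1,2-reduction of the C8 ketone (hydride anti to the C7 silyloxy group) and C5 chlorination of an azaphilone 6,8-dione.
- The azaphilone bicycle comes from enantioselective hydroxylative dearomatisation of a resorcinol keto-aldehyde by a flavin-dependent monooxygenase. The carbocycle is the former arene; the pyran ring closes second, by spontaneous cyclodehydration.
- The keto-aldehyde comes from gold-catalysed cycloisomerisation/hydration of an ortho-alkynylbenzaldehyde, itself made by Sonogashira coupling of a bromo-resorcinol aldehyde with an (E)-enyne diol.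
- The enyne diol comes from chelation-controlled MeMgBr addition to an α-PMB-oxy diynone and directed trans-reduction. The diynone derives from (2S,3S)-3-methylpentane-1,2-diol, made by Me3Al opening of the Sharpless epoxide of (E)-pent-2-en-1-ol (first stereocentres, set catalytically).
- The aryl bromide comes from 2,6-dimethoxytoluene by C–H borylation/bromination, formylation and demethylation.

Assumption: the AfoD-type flavin-dependent monooxygenase gives the (7S) non-chlorinated bicycle (its AzaH-type homologue gives the antipode); (7S) becomes (7R) on C5 chlorination by a CIP priority change only, with no change in geometry.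

**Side-chain fragment**

Step 1
Reactants: 1 (E)-pent-2-en-1-ol
Product: 2 [(2R,3R)-3-ethyloxiran-2-yl]methanol
Conditions: Ti(OiPr)4 (5 mol%), D-(−)-diethyl tartrate (6 mol%), tBuOOH, 4 Å MS, CH2Cl2, −20 °C
Reagents that add atoms: tert-butyl hydroperoxide, CC(C)(C)OO
Why: Sharpless asymmetric epoxidation, in which the titanium–D-tartrate catalyst delivers oxygen to one face of the E-allylic alcohol and gives the (2R,3R)-epoxide (about 95% ee), fixing the future C4' centre by catalyst control.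

Step 2
Reactants: 2 [(2R,3R)-3-ethyloxiran-2-yl]methanol
Product: 3 (2S,3S)-3-methylpentane-1,2-diol
Conditions: Me3Al (3 equiv), CH2Cl2/hexane, 0 °C → rt; aq. work-up
Reagents that add atoms: trimethylaluminium, C[Al](C)C
Why: Aluminium-alkoxide-directed epoxide opening delivers methyl to C3 with SN2 inversion, so the trans-epoxide gives the anti 2-hydroxy/3-methyl pattern, that is the future C5' centre (the minor 1,3-diol is removed by chromatography).

Step 3
Reactants: 3 (2S,3S)-3-methylpentane-1,2-diol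
Product: 4 (4S)-4-[(2S)-butan-2-yl]-2-(4-methoxyphenyl)-1,3-dioxolane (both C2 epimers)
Conditions: 4-methoxybenzaldehyde dimethyl acetal, PPTS (cat.), CH2Cl2, rt
Reagents that add atoms: 4-methoxybenzaldehyde dimethyl acetal, COc1ccc(C(OC)OC)cc1
Why: Acid-catalysed transacetalisation of the 1,2-diol touches no stereocentre, and the acetal-carbon mixture converges in the next step.

Step 4
Reactants: 4 (4S)-4-[(2S)-butan-2-yl]-2-(4-methoxyphenyl)-1,3-dioxolane
Product: 5 (2S,3S)-2-[(4-methoxyphenyl)methoxy]-3-methylpentan-1-ol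
Conditions: iBu2AlH (3 equiv), CH2Cl2, −78 → 0 °C
Reagents that add atoms: none
Why: Regioselective reductive acetal opening, in which aluminium binds the less hindered primary oxygen and hydride quenches the oxocarbenium ion, leaving the PMB group on the secondary oxygen.

Step 5
Reactants: 5 (2S,3S)-2-[(4-methoxyphenyl)methoxy]-3-methylpentan-1-ol
Product: 6 (2S,3S)-2-[(4-methoxyphenyl)methoxy]-3-methylpentanal
Conditions: TEMPO (10 mol%), PhI(OAc)2, CH2Cl2, rt; used crude
Reagents that add atoms: none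
Why: Oxoammonium (TEMPO) oxidation stops at the aldehyde under non-basic conditions, so the α-alkoxy centre is not epimerised.

Step 6
Reactants: 6 (2S,3S)-2-[(4-methoxyphenyl)methoxy]-3-methylpentanal; 7 1,4-bis(trimethylsilyl)buta-1,3-diyne
Product: 9 (5RS,6S,7S)-6-[(4-methoxyphenyl)methoxy]-7-methyl-1-(trimethylsilyl)nona-1,3-diyn-5-ol, via lithium 4-(trimethylsilyl)buta-1,3-diynide 8 (not isolated)
Conditions: 7, MeLi·LiBr (1 equiv), THF, 0 °C → rt; then 6, −78 °C; aq. NH4Cl
Reagents that add atoms: none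
Why: Mono-desilylation of the bis-silyl diyne by MeLi gives the lithium diynide, which adds 1,2 to the aldehyde; the new carbinol centre is unimportant because it is oxidised next.

Step 7
Reactants: 9 (5RS,6S,7S)-6-[(4-methoxyphenyl)methoxy]-7-methyl-1-(trimethylsilyl)nona-1,3-diyn-5-ol
Product: 10 (6S,7S)-6-[(4-methoxyphenyl)methoxy]-7-methyl-1-(trimethylsilyl)nona-1,3-diyn-5-one
Conditions: Dess–Martin periodinane, CH2Cl2, 0 °C → rt
Reagents that add atoms: none
Why: Dess–Martin oxidation of the activated propargylic alcohol is fast and neutral, giving the diynone without epimerising C6.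

Step 8
Reactants: 10 (6S,7S)-6-[(4-methoxyphenyl)methoxy]-7-methyl-1-(trimethylsilyl)nona-1,3-diyn-5-one
Product: 11 (5R,6S,7S)-6-[(4-methoxyphenyl)methoxy]-5,7-dimethyl-1-(trimethylsilyl)nona-1,3-diyn-5-ol
Conditions: MeMgBr (3 equiv), THF, −78 °C; aq. NH4Cl
Reagents that add atoms: methylmagnesium bromide, C[Mg]Br
Why: Cram-chelate-controlled Grignard 1,2-addition, in which magnesium bridges the carbonyl and PMB-ether oxygens and methyl attacks from the face of the α-hydrogen (anti to the sec-butyl group), setting the tertiary carbinol as (5R).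

Step 9
Reactants: 11 (5R,6S,7S)-6-[(4-methoxyphenyl)methoxy]-5,7-dimethyl-1-(trimethylsilyl)nona-1,3-diyn-5-ol
Product: 12 (3E,5R,6S,7S)-6-[(4-methoxyphenyl)methoxy]-5,7-dimethyl-1-(trimethylsilyl)non-3-en-1-yn-5-ol
Conditions: NaAlH2(OCH2CH2OMe)2, THF, 0 °C → rt; aq. work-up
Reagents that add atoms: none
Why: Alkoxide-directed trans-hydroalumination reduces only the triple bond next to the hydroxyl group, giving the (E)-alkene and leaving the distal silyl alkyne intact.

Step 10
Reactants: 12 (3E,5R,6S,7S)-6-[(4-methoxyphenyl)methoxy]-5,7-dimethyl-1-(trimethylsilyl)non-3-en-1-yn-5-ol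
Product: 13 (3E,5R,6S,7S)-6-[(4-methoxyphenyl)methoxy]-5,7-dimethylnon-3-en-1-yn-5-ol
Conditions: K2CO3 (cat.), MeOH, rt
Reagents that add atoms: none
Why: Methoxide-mediated protodesilylation of the alkynylsilane frees the terminal alkyne without touching the ether or the alkene.

Step 11
Reactants: 13 (3E,5R,6S,7S)-6-[(4-methoxyphenyl)methoxy]-5,7-dimethylnon-3-en-1-yn-5-ol
Product: 14 (3E,5R,6S,7S)-5,7-dimethylnon-3-en-1-yne-5,6-diol
Conditions: DDQ, CH2Cl2/pH 7 buffer (10:1), 0 °C; then AcOH/THF/H2O, rt if any anisylidene acetal has formed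
Reagents that add atoms: none
Why: Oxidative cleavage of the PMB ether by DDQ (benzylic hydride abstraction, then hydrolysis) leaves the C–O bond and both stereocentres untouched.

**Arene fragment**

Step 12
Reactants: 15 1,3-dimethoxy-2-methylbenzene
Product: 17 5-bromo-1,3-dimethoxy-2-methylbenzene, via arylboronic pinacol ester 16 (not isolated)
Conditions: [Ir(OMe)(cod)]2 (1.5 mol%), 4,4'-di-tert-butyl-2,2'-bipyridine (3 mol%), B2pin2, THF, 80 °C; then CuBr2 (3 equiv), MeOH/H2O, 80 °C
Reagents that add atoms: copper dibromide, [Cu+2].[Br-].[Br-]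
Why: Sterically governed iridium-catalysed C–H borylation occurs only at the position flanked by two hydrogens, and copper-mediated bromodeboronation then gives the bromide meta to both methoxy groups.

Step 13
Reactants: 17 5-bromo-1,3-dimethoxy-2-methylbenzene
Product: 18 6-bromo-2,4-dimethoxy-3-methylbenzaldehyde
Conditions: POCl3, DMF, 0 → 90 °C; then aq. NaOAc
Reagents that add atoms: N,N-dimethylformamide, CN(C)C=O; water, O
Why: Vilsmeier–Haack formylation attacks the only open ring positions, which are equivalent and activated ortho/para by the two methoxy groups, so one aldehyde results.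

Step 14
Reactants: 18 6-bromo-2,4-dimethoxy-3-methylbenzaldehyde
Product: 19 6-bromo-2,4-dihydroxy-3-methylbenzaldehyde
Conditions: BBr3 (4 equiv), CH2Cl2, −78 °C → rt; H2O
Reagents that add atoms: none
Why: Lewis-acid-mediated cleavage of both aryl methyl ethers by BBr3 (bromide SN2 at methyl) frees the resorcinol while the aldehyde and the aryl bromide survive.

**Fragment union and end game**

Step 15
Reactants: 14 (3E,5R,6S,7S)-5,7-dimethylnon-3-en-1-yne-5,6-diol; 19 6-bromo-2,4-dihydroxy-3-methylbenzaldehyde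
Product: 20 6-[(3E,5R,6S,7S)-5,6-dihydroxy-5,7-dimethylnon-3-en-1-yn-1-yl]-2,4-dihydroxy-3-methylbenzaldehyde
Conditions: PdCl2(PPh3)2 (5 mol%), CuI (10 mol%), Et3N, DMF (degassed), 60 °C
Reagents that add atoms: none
Why: Sonogashira coupling proceeds because the ortho-formyl group activates the C–Br bond, and it tolerates the free phenols and alcohols and keeps the alkene geometry.

Step 16
Reactants: 20 6-[(3E,5R,6S,7S)-5,6-dihydroxy-5,7-dimethylnon-3-en-1-yn-1-yl]-2,4-dihydroxy-3-methylbenzaldehyde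
Product: 22 2,4-dihydroxy-6-[(3E,5R,6S,7S)-5,6-dihydroxy-5,7-dimethyl-2-oxonon-3-en-1-yl]-3-methylbenzaldehyde, via 2-benzopyrylium trifluoroacetate 21 (not isolated)
Conditions: Au(OAc)3 (5 mol%), TFA (2 equiv), ClCH2CH2Cl, rt, 10 min; then THF/K2HPO4–KH2PO4 buffer pH 7, rt
Reagents that add atoms: water, O
Why: Carbonyl-assisted 6-endo-dig cycloisomerisation by the π-acidic gold catalyst gives the 2-benzopyrylium ion, whose hydrolysis at C1 and ring opening amount to a regiospecific alkyne hydration that places the ketone on the carbon remote from the ring.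

Step 17
Reactants: 22 2,4-dihydroxy-6-[(3E,5R,6S,7S)-5,6-dihydroxy-5,7-dimethyl-2-oxonon-3-en-1-yl]-3-methylbenzaldehyde
Product: 24 (7S)-3-[(1E,3R,4S,5S)-3,4-dihydroxy-3,5-dimethylhept-1-en-1-yl]-7-hydroxy-7-methyl-6H-isochromene-6,8(7H)-dione, via ortho-quinol 23 (not isolated)
Conditions: flavin-dependent monooxygenase (AfoD-type, FAD), NADP+ (cat.), phosphite dehydrogenase, Na2HPO3, air, K2HPO4/KH2PO4 buffer pH 8.0, DMSO (5% v/v), 30 °C
Reagents that add atoms: dioxygen, O=O
Why: Biocatalytic hydroxylative dearomatisation, in which the enzyme-bound flavin hydroperoxide hydroxylates the methyl-bearing carbon between the two phenolic oxygens on one face only (setting C7), after which the ortho-quinol cyclodehydrates spontaneously to close the pyran ring.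

Step 18
Reactants: 24 (7S)-3-[(1E,3R,4S,5S)-3,4-dihydroxy-3,5-dimethylhept-1-en-1-yl]-7-hydroxy-7-methyl-6H-isochromene-6,8(7H)-dione
Product: 25 (7R)-5-chloro-3-[(1E,3R,4S,5S)-3,4-dihydroxy-3,5-dimethylhept-1-en-1-yl]-7-hydroxy-7-methyl-6H-isochromene-6,8(7H)-dione
Conditions: N-chlorosuccinimide (1.05 equiv), MeCN, 0 °C → rt
Reagents that add atoms: N-chlorosuccinimide, ClN1C(=O)CCC1=O
Why: Electrophilic chlorination occurs at C5, the nucleophilic α-carbon of the doubly vinylogous ester (attack there gives a pyrylium-stabilised cation), and no stereocentre is affected.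

Step 19
Reactants: 25 (7R)-5-chloro-3-[(1E,3R,4S,5S)-3,4-dihydroxy-3,5-dimethylhept-1-en-1-yl]-7-hydroxy-7-methyl-6H-isochromene-6,8(7H)-dione
Product: 26 (7R)-5-chloro-3-[(1E,3R,4S,5S)-3,5-dimethyl-3,4-bis(triethylsilyloxy)hept-1-en-1-yl]-7-methyl-7-(triethylsilyloxy)-6H-isochromene-6,8(7H)-dione
Conditions: Et3SiOTf (4.5 equiv), 2,6-lutidine (6 equiv), CH2Cl2, −78 → 0 °C; aq. NaHCO3
Reagents that add atoms: triethylsilyl trifluoromethanesulfonate, CC[Si](CC)(CC)OS(=O)(=O)C(F)(F)F
Why: Silylation with the silyl triflate and a hindered base caps all three hydroxyls, including the two tertiary ones, which turns the C7 oxygen into a bulky, non-chelating, non-directing group for the next step.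

Step 20
Reactants: 26 (7R)-5-chloro-3-[(1E,3R,4S,5S)-3,5-dimethyl-3,4-bis(triethylsilyloxy)hept-1-en-1-yl]-7-methyl-7-(triethylsilyloxy)-6H-isochromene-6,8(7H)-dione
Product: 27 (7R,8R)-5-chloro-3-[(1E,3R,4S,5S)-3,5-dimethyl-3,4-bis(triethylsilyloxy)hept-1-en-1-yl]-8-hydroxy-7-methyl-7-(triethylsilyloxy)-7,8-dihydro-6H-isochromen-6-one
Conditions: NaBH4 (0.5 equiv), CeCl3·7H2O (1.2 equiv), MeOH/THF, −78 °C; acetone quench
Reagents that add atoms: none
Why: Luche 1,2-reduction is expected at C8, the more ketone-like carbonyl (C6 is deactivated as a pyranylidene-conjugated vinylogous ester), with hydride adding anti to the pseudo-axial C7 silyloxy group (polar Felkin–Anh), which gives the cis 7,8-dioxygen pattern, that is (8R).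

Step 21
Reactants: 27 (7R,8R)-5-chloro-3-[(1E,3R,4S,5S)-3,5-dimethyl-3,4-bis(triethylsilyloxy)hept-1-en-1-yl]-8-hydroxy-7-methyl-7-(triethylsilyloxy)-7,8-dihydro-6H-isochromen-6-one
Product: 28 (7R,8R)-5-chloro-3-[(1E,3R,4S,5S)-3,4-dihydroxy-3,5-dimethylhept-1-en-1-yl]-7,8-dihydroxy-7-methyl-7,8-dihydro-6H-isochromen-6-one
Conditions: HF·pyridine, pyridine, THF, 0 °C → rt
Reagents that add atoms: none
Why: Fluoride-driven desilylation removes all three triethylsilyl groups under buffered, non-basic conditions that spare the base-sensitive pyran ring and the allylic alcohols.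

**Compound list**
1 | (E)-pent-2-en-1-ol | CC/C=C/CO | starting material
2 | [(2R,3R)-3-ethyloxiran-2-yl]methanol | CC[C@H]1O[C@@H]1CO | intermediate
3 | (2S,3S)-3-methylpentane-1,2-diol | CC[C@H](C)[C@H](O)CO | intermediate
4 | (4S)-4-[(2S)-butan-2-yl]-2-(4-methoxyphenyl)-1,3-dioxolane (C2 epimers) | CC[C@H](C)[C@H]1COC(c2ccc(OC)cc2)O1 | intermediate
5 | (2S,3S)-2-[(4-methoxyphenyl)methoxy]-3-methylpentan-1-ol | CC[C@H](C)[C@H](OCc1ccc(OC)cc1)CO | intermediate
6 | (2S,3S)-2-[(4-methoxyphenyl)methoxy]-3-methylpentanal | CC[C@H](C)[C@H](OCc1ccc(OC)cc1)C=O | intermediate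
7 | 1,4-bis(trimethylsilyl)buta-1,3-diyne | C[Si](C)(C)C#CC#C[Si](C)(C)C | starting material
8 | lithium 4-(trimethylsilyl)buta-1,3-diynide | [Li+].[C-]#CC#C[Si](C)(C)C | intermediate
9 | (5RS,6S,7S)-6-[(4-methoxyphenyl)methoxy]-7-methyl-1-(trimethylsilyl)nona-1,3-diyn-5-ol | CC[C@H](C)[C@H](OCc1ccc(OC)cc1)C(O)C#CC#C[Si](C)(C)C | intermediate
10 | (6S,7S)-6-[(4-methoxyphenyl)methoxy]-7-methyl-1-(trimethylsilyl)nona-1,3-diyn-5-one | CC[C@H](C)[C@H](OCc1ccc(OC)cc1)C(=O)C#CC#C[Si](C)(C)C | intermediate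
11 | (5R,6S,7S)-6-[(4-methoxyphenyl)methoxy]-5,7-dimethyl-1-(trimethylsilyl)nona-1,3-diyn-5-ol | CC[C@H](C)[C@H](OCc1ccc(OC)cc1)[C@](C)(O)C#CC#C[Si](C)(C)C | intermediate
12 | (3E,5R,6S,7S)-6-[(4-methoxyphenyl)methoxy]-5,7-dimethyl-1-(trimethylsilyl)non-3-en-1-yn-5-ol | CC[C@H](C)[C@H](OCc1ccc(OC)cc1)[C@](C)(O)/C=C/C#C[Si](C)(C)C | intermediate
13 | (3E,5R,6S,7S)-6-[(4-methoxyphenyl)methoxy]-5,7-dimethylnon-3-en-1-yn-5-ol | CC[C@H](C)[C@H](OCc1ccc(OC)cc1)[C@](C)(O)/C=C/C#C | intermediate
14 | (3E,5R,6S,7S)-5,7-dimethylnon-3-en-1-yne-5,6-diol | CC[C@H](C)[C@H](O)[C@](C)(O)/C=C/C#C | intermediate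
15 | 1,3-dimethoxy-2-methylbenzene (2,6-dimethoxytoluene) | COc1cccc(OC)c1C | starting material
16 | 2-(3,5-dimethoxy-4-methylphenyl)-4,4,5,5-tetramethyl-1,3,2-dioxaborolane | COc1cc(B2OC(C)(C)C(C)(C)O2)cc(OC)c1C | intermediate
17 | 5-bromo-1,3-dimethoxy-2-methylbenzene | COc1cc(Br)cc(OC)c1C | intermediate
18 | 6-bromo-2,4-dimethoxy-3-methylbenzaldehyde | COc1cc(Br)c(C=O)c(OC)c1C | intermediate
19 | 6-bromo-2,4-dihydroxy-3-methylbenzaldehyde | Cc1c(O)cc(Br)c(C=O)c1O | intermediate
20 | 6-[(3E,5R,6S,7S)-5,6-dihydroxy-5,7-dimethylnon-3-en-1-yn-1-yl]-2,4-dihydroxy-3-methylbenzaldehyde | CC[C@H](C)[C@H](O)[C@](C)(O)/C=C/C#Cc1cc(O)c(C)c(O)c1C=O | intermediate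
21 | 3-[(1E,3R,4S,5S)-3,4-dihydroxy-3,5-dimethylhept-1-en-1-yl]-6,8-dihydroxy-7-methylisochromenylium trifluoroacetate | CC[C@H](C)[C@H](O)[C@](C)(O)/C=C/c1cc2cc(O)c(C)c(O)c2c[o+]1.[O-]C(=O)C(F)(F)F | intermediate
22 | 2,4-dihydroxy-6-[(3E,5R,6S,7S)-5,6-dihydroxy-5,7-dimethyl-2-oxonon-3-en-1-yl]-3-methylbenzaldehyde | CC[C@H](C)[C@H](O)[C@](C)(O)/C=C/C(=O)Cc1cc(O)c(C)c(O)c1C=O | intermediate
23 | (5S)-2-[(3E,5R,6S,7S)-5,6-dihydroxy-5,7-dimethyl-2-oxonon-3-en-1-yl]-4,5-dihydroxy-5-methyl-6-oxocyclohexa-1,3-diene-1-carbaldehyde | CC[C@H](C)[C@H](O)[C@](C)(O)/C=C/C(=O)CC1=C(C=O)C(=O)[C@@](C)(O)C(O)=C1 | intermediate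
24 | (7S)-3-[(1E,3R,4S,5S)-3,4-dihydroxy-3,5-dimethylhept-1-en-1-yl]-7-hydroxy-7-methyl-6H-isochromene-6,8(7H)-dione | CC[C@H](C)[C@H](O)[C@](C)(O)/C=C/C1=CC2=CC(=O)[C@](C)(O)C(=O)C2=CO1 | intermediate
25 | (7R)-5-chloro-3-[(1E,3R,4S,5S)-3,4-dihydroxy-3,5-dimethylhept-1-en-1-yl]-7-hydroxy-7-methyl-6H-isochromene-6,8(7H)-dione | CC[C@H](C)[C@H](O)[C@](C)(O)/C=C/C1=CC2=C(Cl)C(=O)[C@](C)(O)C(=O)C2=CO1 | intermediate
26 | (7R)-5-chloro-3-[(1E,3R,4S,5S)-3,5-dimethyl-3,4-bis(triethylsilyloxy)hept-1-en-1-yl]-7-methyl-7-(triethylsilyloxy)-6H-isochromene-6,8(7H)-dione | CC[C@H](C)[C@H](O[Si](CC)(CC)CC)[C@](C)(O[Si](CC)(CC)CC)/C=C/C1=CC2=C(Cl)C(=O)[C@](C)(O[Si](CC)(CC)CC)C(=O)C2=CO1 | intermediate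
27 | (7R,8R)-5-chloro-3-[(1E,3R,4S,5S)-3,5-dimethyl-3,4-bis(triethylsilyloxy)hept-1-en-1-yl]-8-hydroxy-7-methyl-7-(triethylsilyloxy)-7,8-dihydro-6H-isochromen-6-one | CC[C@H](C)[C@H](O[Si](CC)(CC)CC)[C@](C)(O[Si](CC)(CC)CC)/C=C/C1=CC2=C(Cl)C(=O)[C@](C)(O[Si](CC)(CC)CC)[C@H](O)C2=CO1 | intermediate
28 | (7R,8R)-5-chloro-3-[(1E,3R,4S,5S)-3,4-dihydroxy-3,5-dimethylhept-1-en-1-yl]-7,8-dihydroxy-7-methyl-7,8-dihydro-6H-isochromen-6-one | CC[C@H](C)[C@H](O)[C@](C)(O)/C=C/C1=CC2=C(Cl)C(=O)[C@](C)(O)[C@H](O)C2=CO1 | target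

**Totals**
Total step count: 21. Longest linear sequence: 18 steps (steps 1–11, then 15–21); the arene branch is 3 steps before the union.

**Three steps most likely to fail, with fallbacks**

Step 16 (gold/TFA cycloisomerisation–hydration). The tertiary allylic alcohol may ionise in acid, or the pyrylium salt may not hydrolyse cleanly. The fallback sets out from 20 and avoids a free pyrylium salt by trapping the cyclised intermediate under neutral conditions: Pd(OAc)2 (5 mol%), p-benzoquinone, MeOH, 1,4-dioxane, rt. This gives the isolable mixed acetal 3-[(1E,3R,4S,5S)-3,4-dihydroxy-3,5-dimethylhept-1-en-1-yl]-1-methoxy-7-methyl-1H-isochromene-6,8-diol F1. Gentle hydrolysis (PPTS cat., wet acetone, rt) then opens it to the keto-aldehyde, and the route is rejoined at 22.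

Step 17 (enzymatic dearomatisation). The monooxygenase may not accept a substrate with the polar diol side chain, or may give low conversion. The fallback sets out from 20 (so it also bypasses 22) and uses copper-mediated asymmetric oxidative dearomatisation: [Cu(MeCN)4]PF6, the (+)-sparteine surrogate diamine, O2, iPr2NEt, DMAP, CH2Cl2, −78 → −10 °C. This gives the alkynyl ortho-quinol (5S)-2-[(3E,5R,6S,7S)-5,6-dihydroxy-5,7-dimethylnon-3-en-1-yn-1-yl]-4,5-dihydroxy-5-methyl-6-oxocyclohexa-1,3-diene-1-carbaldehyde F2. Cycloisomerisation with CuI (cat.) and iPr2NEt in CH2Cl2 then closes the pyran ring, and the route is rejoined at 24.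

Step 20 (C8 reduction). Hydride may attack C6 or C1, or give the trans 7,8-diol; this step rests on reasoning rather than on a close precedent. The fallback sets out from unprotected 25 and replaces hydride chemistry by a biocatalytic reduction: a ketoreductase (NADPH-dependent short-chain dehydrogenase/reductase, with NADP+ and phosphite dehydrogenase/Na2HPO3 recycling, pH 7 buffer, 30 °C), chosen from a panel for the (8R)-alcohol. This bypasses 26 and 27 and rejoins the route directly at 28; it makes no compound outside the list (entry F0).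

**Further compounds**
F1 | step 16 | 3-[(1E,3R,4S,5S)-3,4-dihydroxy-3,5-dimethylhept-1-en-1-yl]-1-methoxy-7-methyl-1H-isochromene-6,8-diol (C1 epimers) | CC[C@H](C)[C@H](O)[C@](C)(O)/C=C/C1=Cc2cc(O)c(C)c(O)c2C(OC)O1
F2 | step 17 | (5S)-2-[(3E,5R,6S,7S)-5,6-dihydroxy-5,7-dimethylnon-3-en-1-yn-1-yl]-4,5-dihydroxy-5-methyl-6-oxocyclohexa-1,3-diene-1-carbaldehyde | CC[C@H](C)[C@H](O)[C@](C)(O)/C=C/C#CC1=C(C=O)C(=O)[C@@](C)(O)C(O)=C1
F0 | step 20 | none | none
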